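The earlier runs and the new flask are calculated with constants of no real substance, and the scatter is random.

- Slowness came first: I asked how slowly target disappears once substrate has nearly stopped feeding it. In the teal run, substrate stood at 1.1% against target at 37.6% at 30.0 min, and target read 10.8% at 60.0 min. That gave me k_loss = 0.0416 /min, the loss constant, meaning the first-order rate constant of target's disappearance.

| flask | substrate | free catalyst | remark | time |
|---|---|---|---|---|
| amber | 0.050 M | 8 mM | run made earlier |  |
| red | 0.025 M | 8 mM | run made earlier |  |
| blue | 0.038 M | 8 mM | run made earlier |  |
| teal | 0.050 M | 16 mM | run made earlier |  |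
| eta | 0.050 M | 8.0 mM | a closed flask charged with all of it at once and left for 80 min | 80 min |
| zeta | 0.050 M | 8.0 mM | one stirred flow tank at steady state, fed with the mixture as stated, mean residence time 400 min |  |
| gamma | 0.050 M | 8.0 mM | one stirred flow tank at steady state, fed with the mixture as stated, mean residence time 80 min |  |
| delta | 0.050 M | 8.0 mM | plug flow through a tube for 80 min, no back-mixing | 80 min |

| run | time / min | target / % | substrate / % |
|---|---|---|---|
| amber | 3.00 | 13.4 | 82.6 |
| amber | 10.0 | 36.3 | 53.4 |
| amber | 15.0 | 42.6 | 37.7 |
| amber | 25.0 | 43.0 | 18.5 |
| amber | 40.0 | 31.1 | 6.2 |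
| amber | 50.0 | 22.4 | 2.6 |
| red | 10.0 | 37.5 | 50.3 |
| red | 20.0 | 45.9 | 24.3 |
| red | 30.0 | 39.5 | 11.7 |
| red | 40.0 | 30.2 | 6.1 |
| red | 50.0 | 22.4 | 2.9 |
| red | 60.0 | 15.8 | 0.8 |
| blue | 4.00 | 18.7 | 77.1 |
| blue | 12.0 | 40.4 | 45.0 |
| blue | 25.0 | 42.3 | 17.9 |
| blue | 40.0 | 30.7 | 6.0 |
| blue | 50.0 | 22.6 | 2.7 |
| blue | 60.0 | 15.7 | 1.3 |
| teal | 6.00 | 43.6 | 46.3 |
| teal | 15.0 | 57.8 | 13.0 |
| teal | 30.0 | 37.6 | 1.1 |
| teal | 50.0 | 17.0 | 0 |
| teal | 60.0 | 10.8 | 0 |

(each reading ± 0.3 percentage points)

- the set-up with the highest amount of target at the outlet or at the end, in percent of the substrate put in ("none" if the first two lie within 2 percentage points) (eta / zeta / gamma / delta / none)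
- amount of target at the outlet or at the end, in percent of the substrate put in, eta
- amount of target at the outlet or at the end, in percent of the substrate put in, zeta
- amount of target at the outlet or at the end, in percent of the substrate put in, gamma
- amount of target at the outlet or at the end, in percent of the substrate put in, delta

- the stated concentrations are those of everything mixed, before any reaction; amounts are the same in each set-up
- the analysis behind the earlier runs scatters by 0.3 percentage points, standard deviation
- the earlier runs were made in a closed, stirred flask

- Substrate in the amber run fell with a pseudo-first-order constant k_sub = 0.0700 /min, which is faster than k_loss.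
- I compared rates at the last amber reading, 50.0 min: the loss of target, k_loss times c(target), ran 5.12 times the supply, k_sub times c(substrate).
- I then turned the question round and asked what eta and delta, which share amber's charge, would need in order to beat gamma. The ratio had risen from 2.98 at 40.0 min, and supply was dying faster than target, so I expected it to go on rising in both.
- Counting amber's leftover substrate as target and letting it decay to 80 min, I reckoned 7.18% for eta and delta.
- In gamma at steady state, supply equals loss plus the outflow of target at the outlet. Target is therefore the conversion, 84.8%, divided by one plus k_loss times the residence time. I reckoned 19.6%, which is 2.73 times my closed-flask figure. Amber's reading of 22.4% at 50.0 min stood above that gamma figure, so eta and delta could go on losing target and still beat gamma if the ratio, averaged from then to 80 min, were about 1.12. The ratio read at 50.0 min was already higher than that.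
- The forecast named gamma, with 19.2% (18% to 20.4%) for gamma, 7.3% for eta, 7.3% for delta and 5.4% for zeta, on the ground that “target loss is first order and uncatalysed”. My gamma figure stood slightly above its figure, and my closed-flask figure slightly below.
- The flasks gave 7.64% in eta, 7.64% in delta, 5.53% in zeta and 18.8% in gamma, so gamma held the most target.

    substrate + free catalyst → catalyst intermediate (k = 9.40 /M/min)
    catalyst intermediate → free catalyst + target (k = 1.80 /min)
    target → over-reaction product (k = 0.0370 /min)
    free catalyst → spent catalyst (k = 4.70 × 10⁻⁵ /min)
    target ⇌ isomer of the product (K = 3.50, k = 0.00790 /min)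

- The half-life of target by the path to over-reaction product alone, 19 min, is shorter than the 88 min of the forward path to isomer of the product alone and short against 80 min, and eta ended with 77.2% of the substrate charged as over-reaction product. Zeta, at 400 min, has k_loss times residence time of 16.6, which makes 5.47% beside the 5.53% at its outlet.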